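Take the 3 questions below: an order of flasks and the percentages of target at its two ends. Reckon them in molar terms first.

| setting | east | north | alder | birch | oak | maple | ash | cedar |
|---|---|---|---|---|---|---|---|---|
| solid substrate | 0.23 M | 0.86 M | 1.0 M | 3.0 M | 2.0 M | 1.5 M | 0.60 M | 0.30 M |
| gas | 200 mM (held) | 200 mM (held) | 200 mM (held) | 200 mM (held) | 200 mM (held) | 200 mM (held) | 200 mM (held) | 200 mM (held) |
| remark | run made earlier | run made earlier |  |  |  |  |  |  |
| time |  |  | 2.0 min | 2.0 min | 2.0 min | 2.0 min | 2.0 min | 2.0 min |

- east (time / s: target / %): 15.0: 1.7; 30.0: 14.6; 50.0: 17.5; 60.0: 23.5
- north (time / s: target / %): 15.0: 0; 30.0: 3.8; 50.0: 9.0; 60.0: 9.3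

(standard deviation of a reading: 1 percentage point)

- solid substrate is a solid; its amount is given per volume of the solution
- at the start none of the solid substrate is in solution
- at the start none of the gas is in solution
- what has only dissolved of solid substrate counts as not reacted

* all flasks from highest to lowest amount of target, in percent of the solid substrate charged, at 2.0 min (alder / birch / oak / maple / ash / cedar)
* the amount of target, in percent of the solid substrate charged of the flask you put first, at 2.0 min
* the amount of target, in percent of the solid substrate charged of the flask you put last, at 2.0 min

Multiply each reading at 60.0 s by its charge. There east reads 0.0541 M of target and north 0.0800 M, so 3.74 times the charge gave 1.48 times the target. Treat a heavy flask as pseudo-zero-order in its charge.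

Next read the slope of north between its second and last readings, 1.58 mM s⁻¹. Run that line back to zero target: it starts after a lag of 9.27 s, a small correction to 2.0 min. Multiply the slope by the time less the lag and divide by the charge, and birch stands at 5.82%.

The weak link is that slope: it rests on a gain of 5.5 percentage points between two readings, each scattering by 1 point. Reforge it by averaging the two early and the two late readings of north. This gives the ceiling rate, 1.92 mM s⁻¹, the molar target gained per second in a heavy flask, as read from north, with a lag of 14.0 s. Birch then comes to 6.78%, and I commit to that.

At the ceiling rate and a fixed time, percent falls as the charge rises, and the last reading of east stands above that of north, so I order the flasks cedar, ash, alder, maple, oak, birch. East gained 0.682 mM s⁻¹ over its late readings, less than the ceiling rate, so I keep that rate for the heavy end and set no number of my own on cedar.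

The forecast gives cedar > ash > alder > maple > oak > birch, with 40% for cedar, which is what first order to completion through the last reading of east gives, and 6.1% for birch, less than my figure, holding that “the reaction appears capped”.

Birch gives 5.10% and cedar 30.1%, and the order is cedar > ash > alder > maple > oak > birch.

    solid substrate ⇌ dissolved substrate, rate k1*(cs1 - [dissolved substrate]) while solid is left; crystals form when [dissolved substrate] > cs1 (solubility = 0.660 M, k = 0.0222 s⁻¹)
    dissolved substrate + coupling partner → target (k = 0.0358 L mol⁻¹ s⁻¹)
    target ⇌ isomer of the product (K = 2.90, k = 0.0120 s⁻¹)
    gas ⇌ coupling partner, rate k4*(csat - [coupling partner]) (kL = 0.231 s⁻¹)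
    solid substrate + target → side product (k = 0.00236 L mol⁻¹ s⁻¹)

At 2.00 min birch also holds 3.06% as isomer of the product, so watch for it beside the target. Put the ceiling rate on oak: it gives 10.2%, and oak gives 8.30%.

Read birch at 30 s instead: the ceiling rate and lag give 1.02%. That flask gives 0.937%.

The data are simulated with constants of no real substance; the scatter is artificial.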